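**Retrosynthetic overview**

1. The target is 1β-[(E)-p-coumaroyloxy]polygodial; the C1 ester, the C11/C12 dialdehyde (Swern of the 11,12-diol) and the diol (reduction of a Δ7-12,11-olide) are disconnected last.
2. The C7=C8 bond comes from a temporary C7 ketone (enol triflate, formate reduction), and the C5 and C9 hydrogens from one α-face hydrogenation of a cross-conjugated 7-oxo-5,8-dien-12,11-olide.
3. Key disconnection: that dienone lactone is opened at C8=C9 (Knoevenagel) and C5=C6 (Horner–Wadsworth–Emmons) to a monocyclic ring A diketone that carries a 4-phosphonoacetoacetate on the C11 oxygen.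
4. Enabling feature: C10 is quaternary, so the ring A ketone carbon C5 and the side-chain ketone carbon C9 form a 1,3-dielectrophile that cannot enolise between the carbonyls; it is matched by the 1,3-dinucleophile C6/C8 of the C6–C7(=O)–C8–C12 unit, held by a temporary C11–O–C12 ester and activated by a temporary C7 carbonyl.
5. Ring order: ring A is bought (2,2,6-trimethylcyclohexanone); the temporary butenolide ring and ring B are closed together in the key step; the lactone ring is opened again in step 13.

Key step: step 9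

Remark: drimane numbering (C1–C10 ring carbons, C11 on C9, C12 on C8) is used for positions throughout, also in the monocyclic precursors.
Remark: the enantiomer of the bisphosphine in step 2 is chosen to be the one that gives the 3R boronate; compounds 3–5 are C2 epimer mixtures, which is harmless because C2 becomes trigonal in step 4.

**Step 1**
Reactants: 1 2,2,6-trimethylcyclohexan-1-one
Product: 2 2,6,6-trimethylcyclohex-2-en-1-one
Conditions: IBX, DMSO, 70 °C
Reagents that add atoms: none
Why: IBX α,β-dehydrogenation of a ketone (Nicolaou oxidation) can engage only the single enolisable α-position, so the 2-ene is the only conjugated enone possible and no stereocentre is formed.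

**Step 2**
Reactants: 2 2,6,6-trimethylcyclohex-2-en-1-one
Product: 4 (3R)-3-hydroxy-2,6,6-trimethylcyclohexan-1-one (C2 epimers), via boronate 3 (not isolated)
Conditions: B2pin2, CuCl (5 mol %), NaOt-Bu (10 mol %), Josiphos (6 mol %; the antipode that leads to the 3R series), MeOH, THF, 23 °C; then 30% H2O2, pH 7 phosphate buffer, 0 °C
Reagents that add atoms: bis(pinacolato)diboron, CC1(C)OB(OC1(C)C)B1OC(C)(C)C(C)(C)O1 (boryl group of 3 only); hydrogen peroxide, OO (oxygen of 4)
Why: Copper-catalysed asymmetric conjugate borylation of the enone followed by stereoretentive C–B oxidation should give the β-hydroxy ketone, the carbinol centre (future C1) being set by the chiral bisphosphine–copper boryl catalyst.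

**Step 3**
Reactants: 4 (3R)-3-hydroxy-2,6,6-trimethylcyclohexan-1-one
Product: 5 (3R)-3-[(tert-butyldimethylsilyl)oxy]-2,6,6-trimethylcyclohexan-1-one (C2 epimers)
Conditions: TBSOTf, 2,6-lutidine, CH2Cl2, −78 to 0 °C
Reagents that add atoms: tert-butyldimethylsilyl triflate, CC(C)(C)[Si](C)(C)OS(=O)(=O)C(F)(F)F
Why: Silyl ether formation with a silyl triflate and a hindered base protects the alcohol without the retro-aldol or β-elimination that stronger bases would cause; no stereocentre changes.

**Step 4**
Reactants: 5 (3R)-3-[(tert-butyldimethylsilyl)oxy]-2,6,6-trimethylcyclohexan-1-one; 6 (benzyloxy)acetaldehyde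
Product: 8 (2S,3R)-2-[2-(benzyloxy)-1-hydroxyethyl]-3-[(tert-butyldimethylsilyl)oxy]-2,6,6-trimethylcyclohexan-1-one (carbinol epimers), via lithium enolate 7 (not isolated)
Conditions: LiN(i-Pr)2, THF, −78 °C; then 6, −78 °C; AcOH, −78 °C
Reagents that add atoms: lithium diisopropylamide, CC(C)[N-]C(C)C.[Li+] (lithium of 7 only)
Why: Directed aldol addition of the only possible lithium enolate should set the quaternary carbon (future C10) with the new chain trans to the silyloxy group, because allylic 1,2-strain with the enolate methyl holds that group pseudoaxial and the aldehyde adds to the opposite face; the carbinol epimers converge in step 5.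

**Step 5**
Reactants: 8 (2S,3R)-2-[2-(benzyloxy)-1-hydroxyethyl]-3-[(tert-butyldimethylsilyl)oxy]-2,6,6-trimethylcyclohexan-1-one
Product: 9 (2S,3R)-2-[(benzyloxy)acetyl]-3-[(tert-butyldimethylsilyl)oxy]-2,6,6-trimethylcyclohexan-1-one
Conditions: Dess–Martin periodinane, CH2Cl2, 23 °C
Reagents that add atoms: none
Why: Dess–Martin oxidation converts both carbinol epimers into one 1,3-diketone under non-basic conditions that avoid retro-aldol cleavage at the quaternary carbon.

**Step 6**
Reactants: 9 (2S,3R)-2-[(benzyloxy)acetyl]-3-[(tert-butyldimethylsilyl)oxy]-2,6,6-trimethylcyclohexan-1-one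
Product: 10 (2S,3R)-3-[(tert-butyldimethylsilyl)oxy]-2-(hydroxyacetyl)-2,6,6-trimethylcyclohexan-1-one
Conditions: H2 (1 atm), 10% Pd/C, EtOAc, 23 °C
Reagents that add atoms: none
Why: Hydrogenolysis of the benzyl ether over palladium on carbon frees the C11 hydroxyl; nothing else in the molecule is reducible under these conditions.

**Step 7**
Reactants: 11 (diethoxyphosphoryl)acetic acid; 12 Meldrum's acid (2,2-dimethyl-1,3-dioxane-4,6-dione)
Product: 13 5-[2-(diethoxyphosphoryl)-1-hydroxyethylidene]-2,2-dimethyl-1,3-dioxane-4,6-dione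
Conditions: DCC, DMAP, CH2Cl2, 0 to 23 °C
Reagents that add atoms: none
Why: Oikawa–Yonemitsu C-acylation of Meldrum's acid by the carbodiimide-activated acid gives the acyl Meldrum's acid, a stable acylketene precursor.

**Step 8**
Reactants: 10 (2S,3R)-3-[(tert-butyldimethylsilyl)oxy]-2-(hydroxyacetyl)-2,6,6-trimethylcyclohexan-1-one; 13 5-[2-(diethoxyphosphoryl)-1-hydroxyethylidene]-2,2-dimethyl-1,3-dioxane-4,6-dione
Product: 14 2-{(1S,6R)-6-[(tert-butyldimethylsilyl)oxy]-1,3,3-trimethyl-2-oxocyclohexyl}-2-oxoethyl 4-(diethoxyphosphoryl)-3-oxobutanoate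
Conditions: toluene, 90 °C
Reagents that add atoms: none
Why: Thermolysis of the acyl Meldrum's acid releases an acylketene that the primary alcohol traps (β-keto ester formation) under neutral conditions that spare the base-sensitive 1,3-diketone.

**Step 9**
Reactants: 14 2-{(1S,6R)-6-[(tert-butyldimethylsilyl)oxy]-1,3,3-trimethyl-2-oxocyclohexyl}-2-oxoethyl 4-(diethoxyphosphoryl)-3-oxobutanoate
Product: 16 1β-[(tert-butyldimethylsilyl)oxy]-7-oxodrima-5,8-dien-12,11-olide, via acylbutenolide 15 (not isolated)
Conditions: DBU, LiCl, 4 Å MS, MeCN, 23 °C, then 70 °C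
Reagents that add atoms: none
Why: Proposed new method: base first enolises the active methylene C8, whose ketone enolate adds to the side-chain ketone C9 in a 5-(enolexo)-exo-trig aldol, and E1cB loss of water gives acylbutenolide 15 (C8=C9); the β-ketophosphonate carbanion at C6 then adds to the ring A ketone C5 in a 6-(enolendo)-exo-trig closure and the oxaphosphetane collapses to the C5=C6 bond of ring B with loss of diethyl phosphate. The closest known reactions are the cyclisation of acyloin acetoacetates to 3-acylbutenolides and the cyclohexenone annulation with 4-phosphonoacetoacetates (conjugate or Knoevenagel addition, then intramolecular Horner–Wadsworth–Emmons olefination), which have not been run as one cascade on a ketone flanked by two quaternary carbons. No stereocentre is formed, because C5, C6, C8 and C9 all end trigonal, and C5 and C9 are set only in step 10. The site selectivity needed (C8 to C9, C6 to C5) is secured by ring size, since the crossed pairings (C8 to C5, C6 to C9) would need seven-membered rings, and by the quaternary C10, which leaves the ring ketone without any α-hydrogen and blocks enolisation between the two carbonyls. The butenolide fixes C10 and C7 cis on the C8=C9 bond, which holds the phosphonate carbon against the hindered C5 carbonyl and, together with the irreversible phosphate loss, is what should overcome the double neopentyl hindrance.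

**Step 10**
Reactants: 16 1β-[(tert-butyldimethylsilyl)oxy]-7-oxodrima-5,8-dien-12,11-olide
Product: 17 1β-[(tert-butyldimethylsilyl)oxy]-7-oxo-5α,8α,9α-H-drimano-12,11-lactone (keto form; C8 enolisable)
Conditions: H2 (4 atm), 10% Pd/C, EtOAc, 23 °C
Reagents that add atoms: none
Why: Heterogeneous catalytic hydrogenation of both electron-poor alkenes should deliver hydrogen from the α-face, opposite the axial C10 methyl (and the axial C4 methyl), which sets 5α-H (trans ring fusion) and 9α-H (C11 on the β-face) in one step, as in the known α-face hydrogenation of 4,4,10-trimethyl-Δ5-octalins.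

**Step 11**
Reactants: 17 1β-[(tert-butyldimethylsilyl)oxy]-7-oxo-5α,8α,9α-H-drimano-12,11-lactone
Product: 18 1β-[(tert-butyldimethylsilyl)oxy]-7-{[(trifluoromethyl)sulfonyl]oxy}drim-7-en-12,11-olide
Conditions: Tf2O, i-Pr2NEt, CH2Cl2, −78 to 0 °C
Reagents that add atoms: triflic anhydride, O=S(=O)(OS(=O)(=O)C(F)(F)F)C(F)(F)F
Why: O-Sulfonylation of the β-keto lactone enol gives the vinyl triflate regioselectively between the two carbonyls, which makes C8 trigonal again and leaves C5 and C9 untouched.

**Step 12**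
Reactants: 18 1β-[(tert-butyldimethylsilyl)oxy]-7-{[(trifluoromethyl)sulfonyl]oxy}drim-7-en-12,11-olide
Product: 19 1β-[(tert-butyldimethylsilyl)oxy]drim-7-en-12,11-olide (lactone C=O is C12, conjugated with C7=C8; CH2–O is C11)
Conditions: Pd(OAc)2 (5 mol %), PPh3, HCO2H, n-Bu3N, DMF, 60 °C
Reagents that add atoms: none
Why: Palladium-catalysed formate reduction of a vinyl triflate (Cacchi reduction) replaces C–OTf by C–H without moving the double bond, so the temporary C7 oxygen leaves behind exactly the C7=C8 bond of the target.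

**Step 13**
Reactants: 19 1β-[(tert-butyldimethylsilyl)oxy]drim-7-en-12,11-olide
Product: 20 1β-[(tert-butyldimethylsilyl)oxy]drim-7-ene-11,12-diol
Conditions: LiAlH4, THF, 0 °C
Reagents that add atoms: none
Why: Hydride reduction of the conjugated lactone to the allylic 1,4-diol is the known conversion of drim-7-en-12,11-olides into drim-7-ene-11,12-diols and spares the silyl ether and the trisubstituted alkene.

**Step 14**
Reactants: 20 1β-[(tert-butyldimethylsilyl)oxy]drim-7-ene-11,12-diol
Product: 21 1β-[(tert-butyldimethylsilyl)oxy]-11,12-(isopropylidenedioxy)drim-7-ene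
Conditions: 2,2-dimethoxypropane, PPTS (cat.), CH2Cl2, 23 °C
Reagents that add atoms: 2,2-dimethoxypropane, COC(C)(C)OC
Why: Acid-catalysed transacetalisation closes the seven-membered acetonide of the allylic 1,4-diol and masks the C11 and C12 oxygens for the acylation at C1.

**Step 15**
Reactants: 21 1β-[(tert-butyldimethylsilyl)oxy]-11,12-(isopropylidenedioxy)drim-7-ene
Product: 22 11,12-(isopropylidenedioxy)drim-7-en-1β-ol
Conditions: n-Bu4NF, THF, 50 °C
Reagents that add atoms: none
Why: Fluoride-mediated desilylation cleaves the hindered secondary silyl ether while the acetonide is inert to fluoride.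

**Step 16**
Reactants: 23 (E)-p-coumaric acid
Product: 25 (E)-3-{4-[(tert-butyldimethylsilyl)oxy]phenyl}prop-2-enoic acid, via silyl ester 24 (not isolated)
Conditions: TBSCl, imidazole, DMF, 23 °C; then AcOH/THF/H2O, 23 °C
Reagents that add atoms: tert-butyldimethylsilyl chloride, CC(C)(C)[Si](C)(C)Cl
Why: Bis-silylation followed by selective hydrolysis of the labile silyl ester (the aryl silyl ether is stable to dilute acetic acid) gives the phenol-protected acid with the E-alkene untouched.

**Step 17**
Reactants: 22 11,12-(isopropylidenedioxy)drim-7-en-1β-ol; 25 (E)-3-{4-[(tert-butyldimethylsilyl)oxy]phenyl}prop-2-enoic acid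
Product: 26 11,12-(isopropylidenedioxy)drim-7-en-1β-yl (E)-3-{4-[(tert-butyldimethylsilyl)oxy]phenyl}prop-2-enoate
Conditions: DCC, DMAP, CH2Cl2, 23 °C
Reagents that add atoms: none
Why: Steglich esterification with DMAP acyl transfer acylates the hindered equatorial C1 hydroxyl with retention at C1.

**Step 18**
Reactants: 26 11,12-(isopropylidenedioxy)drim-7-en-1β-yl (E)-3-{4-[(tert-butyldimethylsilyl)oxy]phenyl}prop-2-enoate
Product: 27 11,12-dihydroxydrim-7-en-1β-yl (E)-3-{4-[(tert-butyldimethylsilyl)oxy]phenyl}prop-2-enoate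
Conditions: AcOH/THF/H2O (3:1:1), 23 °C
Reagents that add atoms: none
Why: Mild aqueous acid hydrolysis of the seven-membered acetal frees the diol while the aryl silyl ether and the cinnamate ester survive.

**Step 19**
Reactants: 27 11,12-dihydroxydrim-7-en-1β-yl (E)-3-{4-[(tert-butyldimethylsilyl)oxy]phenyl}prop-2-enoate
Product: 28 11,12-dioxodrim-7-en-1β-yl (E)-3-{4-[(tert-butyldimethylsilyl)oxy]phenyl}prop-2-enoate
Conditions: (COCl)2, DMSO, CH2Cl2, −78 °C; then Et3N, −78 to 0 °C
Reagents that add atoms: none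
Why: Swern oxidation activates both primary alcohols at −78 °C before a lactol can form, the known last step from drim-7-ene-11,12-diol to polygodial, and should leave the 9-formyl stereocentre intact at low temperature.

**Step 20**
Reactants: 28 11,12-dioxodrim-7-en-1β-yl (E)-3-{4-[(tert-butyldimethylsilyl)oxy]phenyl}prop-2-enoate
Product: 29 1β-[(E)-p-coumaroyloxy]polygodial, (1R,5S,9R,10S)-11,12-dioxodrim-7-en-1-yl (E)-3-(4-hydroxyphenyl)prop-2-enoate
Conditions: HF·pyridine, pyridine, THF, 0 °C
Reagents that add atoms: none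
Why: Fluoride cleavage of the aryl silyl ether under buffered, non-basic conditions should leave the base-sensitive C9 centre, the enal and the ester untouched.

**Compound list**

1 | 2,2,6-trimethylcyclohexan-1-one | CC1CCCC(C)(C)C1=O | starting material
2 | 2,6,6-trimethylcyclohex-2-en-1-one | CC1=CCCC(C)(C)C1=O | intermediate
3 | (3R)-2,6,6-trimethyl-3-(4,4,5,5-tetramethyl-1,3,2-dioxaborolan-2-yl)cyclohexan-1-one (C2 epimers) | CC1(C)CC[C@@H](B2OC(C)(C)C(C)(C)O2)C(C)C1=O | intermediate (not isolated)
4 | (3R)-3-hydroxy-2,6,6-trimethylcyclohexan-1-one (C2 epimers) | CC1(C)CC[C@@H](O)C(C)C1=O | intermediate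
5 | (3R)-3-[(tert-butyldimethylsilyl)oxy]-2,6,6-trimethylcyclohexan-1-one (C2 epimers) | CC1(C)CC[C@@H](O[Si](C)(C)C(C)(C)C)C(C)C1=O | intermediate
6 | (benzyloxy)acetaldehyde | O=CCOCc1ccccc1 | starting material
7 | lithium (3R)-3-[(tert-butyldimethylsilyl)oxy]-2,6,6-trimethylcyclohex-1-en-1-olate | [Li+].CC1(C)CC[C@@H](O[Si](C)(C)C(C)(C)C)C(C)=C1[O-] | intermediate (not isolated)
8 | (2S,3R)-2-[2-(benzyloxy)-1-hydroxyethyl]-3-[(tert-butyldimethylsilyl)oxy]-2,6,6-trimethylcyclohexan-1-one (carbinol epimers) | CC1(C)CC[C@@H](O[Si](C)(C)C(C)(C)C)[C@](C)(C(O)COCc2ccccc2)C1=O | intermediate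
9 | (2S,3R)-2-[(benzyloxy)acetyl]-3-[(tert-butyldimethylsilyl)oxy]-2,6,6-trimethylcyclohexan-1-one | CC1(C)CC[C@@H](O[Si](C)(C)C(C)(C)C)[C@](C)(C(=O)COCc2ccccc2)C1=O | intermediate
10 | (2S,3R)-3-[(tert-butyldimethylsilyl)oxy]-2-(hydroxyacetyl)-2,6,6-trimethylcyclohexan-1-one | CC1(C)CC[C@@H](O[Si](C)(C)C(C)(C)C)[C@](C)(C(=O)CO)C1=O | intermediate
11 | (diethoxyphosphoryl)acetic acid | CCOP(=O)(CC(=O)O)OCC | starting material
12 | Meldrum's acid (2,2-dimethyl-1,3-dioxane-4,6-dione) | CC1(C)OC(=O)CC(=O)O1 | starting material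
13 | 5-[2-(diethoxyphosphoryl)-1-hydroxyethylidene]-2,2-dimethyl-1,3-dioxane-4,6-dione | CCOP(=O)(OCC)CC(O)=C1C(=O)OC(C)(C)OC1=O | intermediate
14 | 2-{(1S,6R)-6-[(tert-butyldimethylsilyl)oxy]-1,3,3-trimethyl-2-oxocyclohexyl}-2-oxoethyl 4-(diethoxyphosphoryl)-3-oxobutanoate | CC1(C)CC[C@@H](O[Si](C)(C)C(C)(C)C)[C@](C)(C(=O)COC(=O)CC(=O)CP(=O)(OCC)OCC)C1=O | intermediate
15 | diethyl [2-(4-{(1S,6R)-6-[(tert-butyldimethylsilyl)oxy]-1,3,3-trimethyl-2-oxocyclohexyl}-2-oxo-2,5-dihydrofuran-3-yl)-2-oxoethyl]phosphonate | CC1(C)CC[C@@H](O[Si](C)(C)C(C)(C)C)[C@](C)(C2=C(C(=O)CP(=O)(OCC)OCC)C(=O)OC2)C1=O | intermediate (not isolated)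
16 | 1β-[(tert-butyldimethylsilyl)oxy]-7-oxodrima-5,8-dien-12,11-olide (10β-methyl) | CC1(C)CC[C@@H](O[Si](C)(C)C(C)(C)C)[C@]2(C)C3=C(C(=O)OC3)C(=O)C=C12 | intermediate
17 | 1β-[(tert-butyldimethylsilyl)oxy]-7-oxo-5α,8α,9α-H-drimano-12,11-lactone (keto form) | CC1(C)CC[C@@H](O[Si](C)(C)C(C)(C)C)[C@]2(C)[C@H]3COC(=O)[C@H]3C(=O)C[C@@H]12 | intermediate
18 | 1β-[(tert-butyldimethylsilyl)oxy]-7-{[(trifluoromethyl)sulfonyl]oxy}drim-7-en-12,11-olide | CC1(C)CC[C@@H](O[Si](C)(C)C(C)(C)C)[C@]2(C)[C@H]3COC(=O)C3=C(OS(=O)(=O)C(F)(F)F)C[C@@H]12 | intermediate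
19 | 1β-[(tert-butyldimethylsilyl)oxy]drim-7-en-12,11-olide | CC1(C)CC[C@@H](O[Si](C)(C)C(C)(C)C)[C@]2(C)[C@H]3COC(=O)C3=CC[C@@H]12 | intermediate
20 | 1β-[(tert-butyldimethylsilyl)oxy]drim-7-ene-11,12-diol | CC1(C)CC[C@@H](O[Si](C)(C)C(C)(C)C)[C@]2(C)[C@@H](CO)C(CO)=CC[C@@H]12 | intermediate
21 | 1β-[(tert-butyldimethylsilyl)oxy]-11,12-(isopropylidenedioxy)drim-7-ene | CC1(C)CC[C@@H](O[Si](C)(C)C(C)(C)C)[C@]2(C)[C@H]3COC(C)(C)OCC3=CC[C@@H]12 | intermediate
22 | 11,12-(isopropylidenedioxy)drim-7-en-1β-ol | CC1(C)CC[C@@H](O)[C@]2(C)[C@H]3COC(C)(C)OCC3=CC[C@@H]12 | intermediate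
23 | (E)-p-coumaric acid | O=C(O)/C=C/c1ccc(O)cc1 | starting material
24 | tert-butyldimethylsilyl (E)-3-{4-[(tert-butyldimethylsilyl)oxy]phenyl}prop-2-enoate | CC(C)(C)[Si](C)(C)OC(=O)/C=C/c1ccc(O[Si](C)(C)C(C)(C)C)cc1 | intermediate (not isolated)
25 | (E)-3-{4-[(tert-butyldimethylsilyl)oxy]phenyl}prop-2-enoic acid | O=C(O)/C=C/c1ccc(O[Si](C)(C)C(C)(C)C)cc1 | intermediate
26 | 11,12-(isopropylidenedioxy)drim-7-en-1β-yl (E)-3-{4-[(tert-butyldimethylsilyl)oxy]phenyl}prop-2-enoate | CC1(C)CC[C@@H](OC(=O)/C=C/c3ccc(O[Si](C)(C)C(C)(C)C)cc3)[C@]2(C)[C@H]4COC(C)(C)OCC4=CC[C@@H]12 | intermediate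
27 | 11,12-dihydroxydrim-7-en-1β-yl (E)-3-{4-[(tert-butyldimethylsilyl)oxy]phenyl}prop-2-enoate | CC1(C)CC[C@@H](OC(=O)/C=C/c3ccc(O[Si](C)(C)C(C)(C)C)cc3)[C@]2(C)[C@@H](CO)C(CO)=CC[C@@H]12 | intermediate
28 | 11,12-dioxodrim-7-en-1β-yl (E)-3-{4-[(tert-butyldimethylsilyl)oxy]phenyl}prop-2-enoate | CC1(C)CC[C@@H](OC(=O)/C=C/c3ccc(O[Si](C)(C)C(C)(C)C)cc3)[C@]2(C)[C@@H](C=O)C(C=O)=CC[C@@H]12 | intermediate
29 | 1β-[(E)-p-coumaroyloxy]polygodial, (1R,5S,9R,10S)-11,12-dioxodrim-7-en-1-yl (E)-3-(4-hydroxyphenyl)prop-2-enoate | CC1(C)CC[C@@H](OC(=O)/C=C/c2ccc(O)cc2)[C@]2(C)[C@@H](C=O)C(C=O)=CC[C@@H]12 | target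

**Step count and risks**

Total step count: 20. Longest linear sequence: 18 steps (steps 1–6, 8–15, 17–20); steps 7 and 16 are side branches.

Steps most likely to fail:

Step 9 (Proposed new method). The phosphonate carbanion may fail to add to the ring ketone between two quaternary carbons, so the cascade would stop at the butenolide or divert into retro-Claisen cleavage of the 1,3-diketone.

Step 4. The β-silyloxy lithium enolate may undergo β-elimination of the silyloxy group, or the aldolate may revert, before the quaternary centre is secured. The fallback sets out from 5 and returns at 8. TMSOTf and Et3N convert 5 into the silyl enol ether F1, the only regioisomer possible. A TiCl4-promoted Mukaiyama aldol addition of F1 to 6 at −78 °C, on the chelated aldehyde and through the same anti approach, then gives 8 without a basic enolate.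

Step 10. The hindered trisubstituted enone alkene may be reduced incompletely, or hydrogen may be delivered to C5 from the β-face. The fallback sets out from 16 and returns at 17. Conjugate transfer hydrogenation of the doubly activated butenolide alkene with Hantzsch ester (CH2Cl2, 23 °C) gives the 9α-H keto lactone F2, hydride reaching C9 from the α-face. Hydrogen-atom-transfer hydrogenation of the remaining enone alkene (Mn(dpm)3, dpm = 2,2,6,6-tetramethylheptane-3,5-dionate, PhSiH3, t-BuOOH, i-PrOH), which favours the thermodynamically preferred trans ring fusion, then gives 17.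

**Further compounds**

F1 | step 4 | tert-butyl({(1R)-2,4,4-trimethyl-3-[(trimethylsilyl)oxy]cyclohex-2-en-1-yl}oxy)dimethylsilane | CC1(C)CC[C@@H](O[Si](C)(C)C(C)(C)C)C(C)=C1O[Si](C)(C)C
F2 | step 10 | 1β-[(tert-butyldimethylsilyl)oxy]-7-oxo-9α-H-drim-5-en-12,11-olide | CC1(C)CC[C@@H](O[Si](C)(C)C(C)(C)C)[C@]2(C)[C@H]3COC(=O)C3C(=O)C=C12
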